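## Retrosynthetic overview

1. Formamide ⇐ tertiary azide ⇐ Markovnikov HAT hydroazidation of an exocyclic methylene on the convex face of a cis-octalin (C–N bond made last).
2. Ring B ⇐ intramolecular alkylation of a primary tosylate by a 2-substituted allylmagnesium chloride.
3. The C4–C4a bond and both of its stereocentres ⇐ Ireland–Claisen rearrangement of a tertiary cyclohex-2-enyl ester (1,3-chirality transfer), which joins two C10 halves. This replaces the usual intramolecular Diels–Alder route to the cis-decalin.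
4. Halves: ring A is bought as (1S,4R)-p-mentha-2,8-dien-1-ol and ene-chlorinated; the chloro-oxane acid comes from (R)-linalool by chloroetherification, hydroboration and oxidation.
5. Ring order: oxane first, ring A from the chiral pool, ring B last.

Assumption: both terpenes are used as bought in high ee, and locants in the text follow the IUPAC name of the target (octalin C1, C4, C4a, C8a; oxane C2, C5).

## Route

Step 1
Reactants: 1 (1S,4R)-1-methyl-4-(prop-1-en-2-yl)cyclohex-2-en-1-ol (p-mentha-2,8-dien-1-ol, OH cis to isopropenyl)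
Product: 2 (1S,4R)-4-(3-chloroprop-1-en-2-yl)-1-methylcyclohex-2-en-1-ol
Conditions: Ca(OCl)2, CO2 (dry ice), CH2Cl2/H2O, 0 °C
Reagents that add atoms: calcium hypochlorite, [Ca+2].[O-]Cl.[O-]Cl
Why: HOCl ene-type allylic chlorination is fastest at the 1,1-disubstituted isopropenyl group (the ring alkene is 1,2-disubstituted and deactivated by the allylic oxygen) and gives the 2-(chloromethyl)allyl unit without touching a stereocentre.

Step 2
Reactants: 3 (R)-linalool, (3R)-3,7-dimethylocta-1,6-dien-3-ol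
Product: 4 (3S,6R)-3-chloro-6-ethenyl-2,2,6-trimethyloxane (Cl trans to vinyl)
Conditions: t-BuOCl, CH2Cl2, −40 → 0 °C, dark; chromatographic removal of the (3R,6R) epimer
Reagents that add atoms: tert-butyl hypochlorite, CC(C)(C)OCl
Why: Chloronium-induced 6-endo (Markovnikov) chloroetherification of the tertiary alcohol onto the trisubstituted alkene keeps C6 from linalool, but the new C3 centre forms with little bias (vinyl and methyl are alike in size), so the roughly 1:1 epimers are separated at this cheap stage.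

Step 3
Reactants: 4 (3S,6R)-3-chloro-6-ethenyl-2,2,6-trimethyloxane
Product: 6 2-[(2R,5S)-5-chloro-2,6,6-trimethyloxan-2-yl]ethan-1-ol, via alkylborane 5 (not isolated)
Conditions: 9-borabicyclo[3.3.1]nonane (9-BBN), THF, 0 °C → rt; then NaOH, H2O2, 0 °C
Reagents that add atoms: hydrogen peroxide, OO
Why: Anti-Markovnikov hydroboration of the monosubstituted alkene with the bulky borane followed by oxidative work-up gives the primary alcohol and affects no stereocentre.

Step 4
Reactants: 6 2-[(2R,5S)-5-chloro-2,6,6-trimethyloxan-2-yl]ethan-1-ol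
Product: 8 2-[(2R,5S)-5-chloro-2,6,6-trimethyloxan-2-yl]acetic acid, via aldehyde 7 (not isolated)
Conditions: 2,2,6,6-tetramethylpiperidin-1-oxyl (TEMPO, 10 mol %), PhI(OAc)2, MeCN/H2O, rt
Reagents that add atoms: water, O
Why: Oxoammonium (TEMPO) oxidation takes the primary alcohol through the aldehyde hydrate to the acid while the ether and the hindered secondary chloride are inert.

Step 5
Reactants: 8 2-[(2R,5S)-5-chloro-2,6,6-trimethyloxan-2-yl]acetic acid; 2 (1S,4R)-4-(3-chloroprop-1-en-2-yl)-1-methylcyclohex-2-en-1-ol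
Product: 11 (1S,4R)-4-(3-chloroprop-1-en-2-yl)-1-methylcyclohex-2-en-1-yl 2-[(2R,5S)-5-chloro-2,6,6-trimethyloxan-2-yl]acetate, via acid chloride 9 (not isolated), via lithium alkoxide 10 (not isolated)
Conditions: 8, (COCl)2, N,N-dimethylformamide (cat.), CH2Cl2, 0 °C → rt, concentrate; 2, n-BuLi (1.0 equiv), THF, −78 °C; combine, −78 → 0 °C
Reagents that add atoms: none
Why: O-Acylation of the hindered tertiary lithium alkoxide by the acid chloride forms the ester under basic conditions that cannot ionise the tertiary allylic C–O bond, and all stereocentres are carried over unchanged.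

Step 6
Reactants: 11 (1S,4R)-4-(3-chloroprop-1-en-2-yl)-1-methylcyclohex-2-en-1-yl 2-[(2R,5S)-5-chloro-2,6,6-trimethyloxan-2-yl]acetate
Product: 14 (2R)-2-[(2R,5S)-5-chloro-2,6,6-trimethyloxan-2-yl]-2-[(1S,6R)-6-(3-chloroprop-1-en-2-yl)-3-methylcyclohex-2-en-1-yl]acetic acid, via silyl ketene acetal 12 (not isolated), via silyl ester 13 (not isolated)
Conditions: LiN(iPr)2, Me3SiCl (in situ), THF/DMPU 4:1, −78 °C → rt; aqueous work-up
Reagents that add atoms: none
Why: In this Ireland–Claisen [3,3] rearrangement the pseudoaxial C–O bond (cis to the chloropropenyl group) delivers the new C–C bond suprafacially to the same ring face (future C4a and cis ring fusion), and the boat transition state usual for cyclohexenyl esters places OSiMe3 and the oxanyl group of the (Z)-ketene acetal exo, away from that cis side chain, which sets the exocyclic centre (future C4) as R.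

Step 7
Reactants: 14 (2R)-2-[(2R,5S)-5-chloro-2,6,6-trimethyloxan-2-yl]-2-[(1S,6R)-6-(3-chloroprop-1-en-2-yl)-3-methylcyclohex-2-en-1-yl]acetic acid
Product: 16 (2S)-2-[(2R,5S)-5-chloro-2,6,6-trimethyloxan-2-yl]-2-[(1S,6R)-6-(3-chloroprop-1-en-2-yl)-3-methylcyclohex-2-en-1-yl]ethan-1-ol, via mixed anhydride 15 (not isolated)
Conditions: i-BuOCOCl, N-methylmorpholine, THF, −15 °C; then NaBH4, MeOH, −15 → 0 °C
Reagents that add atoms: none
Why: Borohydride reduction of the isobutyl mixed carbonic anhydride reduces only the activated carboxyl group, sparing both chlorides and all alkenes (the descriptor changes from R to S only because of CIP priorities).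

Step 8
Reactants: 16 (2S)-2-[(2R,5S)-5-chloro-2,6,6-trimethyloxan-2-yl]-2-[(1S,6R)-6-(3-chloroprop-1-en-2-yl)-3-methylcyclohex-2-en-1-yl]ethan-1-ol
Product: 17 (2S)-2-[(2R,5S)-5-chloro-2,6,6-trimethyloxan-2-yl]-2-[(1S,6R)-6-(3-chloroprop-1-en-2-yl)-3-methylcyclohex-2-en-1-yl]ethyl 4-methylbenzenesulfonate
Conditions: TsCl, Et3N, 4-(dimethylamino)pyridine (cat.), CH2Cl2, 0 °C
Reagents that add atoms: 4-toluenesulfonyl chloride, Cc1ccc(cc1)S(Cl)(=O)=O
Why: Sulfonylation of the only hydroxyl group gives a leaving group that, unlike a halide, is inert to magnesium metal in the next step.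

Step 9
Reactants: 17 (2S)-2-[(2R,5S)-5-chloro-2,6,6-trimethyloxan-2-yl]-2-[(1S,6R)-6-(3-chloroprop-1-en-2-yl)-3-methylcyclohex-2-en-1-yl]ethyl 4-methylbenzenesulfonate
Product: 19 (4R,4aS,8aR)-4-[(2R,5S)-5-chloro-2,6,6-trimethyloxan-2-yl]-6-methyl-1-methylidene-1,2,3,4,4a,7,8,8a-octahydronaphthalene, via allyl Grignard 18 (not isolated)
Conditions: Mg turnings (1,2-dibromoethane-activated), THF, slow addition at high dilution, 0 °C; then Li2CuCl4 (5 mol %), 0 °C → rt
Reagents that add atoms: none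
Why: Barbier-type insertion of Mg into the allylic C–Cl bond (tosylate and secondary chloride are inert) gives a symmetric 2-substituted allylmagnesium chloride that closes ring B by copper-assisted intramolecular SN2 alkylation of the primary tosylate, where either allyl terminus gives the same six-membered ring and no stereocentre is created.

Step 10
Reactants: 19 (4R,4aS,8aR)-4-[(2R,5S)-5-chloro-2,6,6-trimethyloxan-2-yl]-6-methyl-1-methylidene-1,2,3,4,4a,7,8,8a-octahydronaphthalene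
Product: 20 (1R,4R,4aS,8aR)-1-azido-4-[(2R,5S)-5-chloro-2,6,6-trimethyloxan-2-yl]-1,6-dimethyl-1,2,3,4,4a,7,8,8a-octahydronaphthalene
Conditions: Co(BF4)2·6H2O (6 mol %), potassium 2-{[(3,5-di-tert-butyl-2-hydroxyphenyl)methylidene]amino}-2,2-diphenylacetate (6 mol %), TsN3, PhSiH3, t-BuOOH (30 mol %), EtOH, rt
Reagents that add atoms: tosyl azide, Cc1ccc(cc1)S(=O)(=O)N=[N+]=[N-]
Why: Mukaiyama-type HAT hydroazidation is faster at the 1,1-disubstituted alkene than at the trisubstituted ring alkene, and the tertiary C1 radical is trapped on the convex face along the equatorial trajectory because the axial face is blocked by the syn-axial C4a–C5 bond of ring A, which sets C1 as R.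

Step 11
Reactants: 20 (1R,4R,4aS,8aR)-1-azido-4-[(2R,5S)-5-chloro-2,6,6-trimethyloxan-2-yl]-1,6-dimethyl-1,2,3,4,4a,7,8,8a-octahydronaphthalene
Product: 23 N-[(1R,4R,4aS,8aR)-4-[(2R,5S)-5-chloro-2,6,6-trimethyloxan-2-yl]-1,6-dimethyl-1,2,3,4,4a,7,8,8a-octahydronaphthalen-1-yl]formamide, via iminophosphorane 21 (not isolated), via amine 22 (not isolated)
Conditions: PMe3, THF, rt; H2O, 50 °C; concentrate; preformed acetic formic anhydride, CH2Cl2, 0 °C
Reagents that add atoms: acetic formic anhydride, CC(=O)OC=O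
Why: Staudinger reduction turns the tertiary azide into the amine with retention at C1 without touching the alkene or the C–Cl bond, and the mixed anhydride then transfers only its formyl group to the hindered amine (N-formylation).

## Compound list

1 | (1S,4R)-1-methyl-4-(prop-1-en-2-yl)cyclohex-2-en-1-ol | C[C@@]1(O)C=C[C@H](C(C)=C)CC1 | starting material
2 | (1S,4R)-4-(3-chloroprop-1-en-2-yl)-1-methylcyclohex-2-en-1-ol | C[C@@]1(O)C=C[C@H](C(CCl)=C)CC1 | intermediate
3 | (R)-linalool, (3R)-3,7-dimethylocta-1,6-dien-3-ol | C=C[C@](C)(O)CCC=C(C)C | starting material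
4 | (3S,6R)-3-chloro-6-ethenyl-2,2,6-trimethyloxane | C=C[C@@]1(C)CC[C@H](Cl)C(C)(C)O1 | intermediate
5 | 9-{2-[(2S,5S)-5-chloro-2,6,6-trimethyloxan-2-yl]ethyl}-9-borabicyclo[3.3.1]nonane | C1CCC2CCCC1B2CC[C@@]3(C)CC[C@H](Cl)C(C)(C)O3 | intermediate
6 | 2-[(2R,5S)-5-chloro-2,6,6-trimethyloxan-2-yl]ethan-1-ol | OCC[C@@]1(C)CC[C@H](Cl)C(C)(C)O1 | intermediate
7 | 2-[(2R,5S)-5-chloro-2,6,6-trimethyloxan-2-yl]acetaldehyde | O=CC[C@@]1(C)CC[C@H](Cl)C(C)(C)O1 | intermediate
8 | 2-[(2R,5S)-5-chloro-2,6,6-trimethyloxan-2-yl]acetic acid | OC(=O)C[C@@]1(C)CC[C@H](Cl)C(C)(C)O1 | intermediate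
9 | 2-[(2R,5S)-5-chloro-2,6,6-trimethyloxan-2-yl]acetyl chloride | ClC(=O)C[C@@]1(C)CC[C@H](Cl)C(C)(C)O1 | intermediate
10 | lithium (1S,4R)-4-(3-chloroprop-1-en-2-yl)-1-methylcyclohex-2-en-1-olate | C[C@@]1([O-])C=C[C@H](C(CCl)=C)CC1.[Li+] | intermediate
11 | (1S,4R)-4-(3-chloroprop-1-en-2-yl)-1-methylcyclohex-2-en-1-yl 2-[(2R,5S)-5-chloro-2,6,6-trimethyloxan-2-yl]acetate | C[C@@]1(OC(=O)C[C@@]2(C)CC[C@H](Cl)C(C)(C)O2)C=C[C@H](C(CCl)=C)CC1 | intermediate
12 | (Z)-trimethylsilyl ketene acetal of 11 (OSiMe3 cis to the oxanyl group) | C[C@@]1(O/C(O[Si](C)(C)C)=C/[C@@]2(C)CC[C@H](Cl)C(C)(C)O2)C=C[C@H](C(CCl)=C)CC1 | intermediate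
13 | trimethylsilyl (2R)-2-[(2R,5S)-5-chloro-2,6,6-trimethyloxan-2-yl]-2-[(1S,6R)-6-(3-chloroprop-1-en-2-yl)-3-methylcyclohex-2-en-1-yl]acetate | CC1=C[C@H]([C@@H](C(=O)O[Si](C)(C)C)[C@@]2(C)CC[C@H](Cl)C(C)(C)O2)[C@H](C(CCl)=C)CC1 | intermediate
14 | (2R)-2-[(2R,5S)-5-chloro-2,6,6-trimethyloxan-2-yl]-2-[(1S,6R)-6-(3-chloroprop-1-en-2-yl)-3-methylcyclohex-2-en-1-yl]acetic acid | CC1=C[C@H]([C@@H](C(O)=O)[C@@]2(C)CC[C@H](Cl)C(C)(C)O2)[C@H](C(CCl)=C)CC1 | intermediate
15 | isobutyl carbonic mixed anhydride of 14 | CC1=C[C@H]([C@@H](C(=O)OC(=O)OCC(C)C)[C@@]2(C)CC[C@H](Cl)C(C)(C)O2)[C@H](C(CCl)=C)CC1 | intermediate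
16 | (2S)-2-[(2R,5S)-5-chloro-2,6,6-trimethyloxan-2-yl]-2-[(1S,6R)-6-(3-chloroprop-1-en-2-yl)-3-methylcyclohex-2-en-1-yl]ethan-1-ol | CC1=C[C@H]([C@@H](CO)[C@@]2(C)CC[C@H](Cl)C(C)(C)O2)[C@H](C(CCl)=C)CC1 | intermediate
17 | 4-methylbenzenesulfonate (tosylate) of 16 | CC1=C[C@H]([C@@H](COS(=O)(=O)c2ccc(C)cc2)[C@@]3(C)CC[C@H](Cl)C(C)(C)O3)[C@H](C(CCl)=C)CC1 | intermediate
18 | allylmagnesium chloride formed from 17 (MgCl in place of the allylic Cl) | CC1=C[C@H]([C@@H](COS(=O)(=O)c2ccc(C)cc2)[C@@]3(C)CC[C@H](Cl)C(C)(C)O3)[C@H](C(C[Mg]Cl)=C)CC1 | intermediate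
19 | (4R,4aS,8aR)-4-[(2R,5S)-5-chloro-2,6,6-trimethyloxan-2-yl]-6-methyl-1-methylidene-1,2,3,4,4a,7,8,8a-octahydronaphthalene | CC1=C[C@H]2[C@@H](CC1)C(=C)CC[C@H]2[C@@]1(C)CC[C@H](Cl)C(C)(C)O1 | intermediate
20 | (1R,4R,4aS,8aR)-1-azido-4-[(2R,5S)-5-chloro-2,6,6-trimethyloxan-2-yl]-1,6-dimethyl-1,2,3,4,4a,7,8,8a-octahydronaphthalene | CC1=C[C@H]2[C@@H](CC1)[C@](C)(N=[N+]=[N-])CC[C@H]2[C@@]1(C)CC[C@H](Cl)C(C)(C)O1 | intermediate
21 | P,P,P-trimethyl iminophosphorane of amine 22 | CC1=C[C@H]2[C@@H](CC1)[C@](C)(N=P(C)(C)C)CC[C@H]2[C@@]1(C)CC[C@H](Cl)C(C)(C)O1 | intermediate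
22 | (1R,4R,4aS,8aR)-4-[(2R,5S)-5-chloro-2,6,6-trimethyloxan-2-yl]-1,6-dimethyl-1,2,3,4,4a,7,8,8a-octahydronaphthalen-1-amine | CC1=C[C@H]2[C@@H](CC1)[C@](C)(N)CC[C@H]2[C@@]1(C)CC[C@H](Cl)C(C)(C)O1 | intermediate
23 | N-[(1R,4R,4aS,8aR)-4-[(2R,5S)-5-chloro-2,6,6-trimethyloxan-2-yl]-1,6-dimethyl-1,2,3,4,4a,7,8,8a-octahydronaphthalen-1-yl]formamide | CC1=C[C@H]2[C@@H](CC1)[C@](C)(NC=O)CC[C@H]2[C@@]1(C)CC[C@H](Cl)C(C)(C)O1 | target

## Step count and risks

Total steps: 11. Longest linear sequence: 10 steps (3 → 23, steps 2 to 11).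

The three steps most likely to fail:

**Step 6 (Ireland–Claisen).** The ester enolate carries a β-alkoxy group and could open the oxane by E1cB elimination before silylation, and the chair/boat balance decides the exocyclic stereocentre. The fallback is an enolate-free Eschenmoser–Claisen rearrangement. It sets out from acid 8 (through its chloride 9) and alcohol 2 and returns at alcohol 16. Chloride 9 is treated with Me2NH to give the N,N-dimethylamide F1, which is O-methylated with MeOTf and treated with NaOMe to give the amide dimethyl acetal F2. Heating F2 with 2 in xylene at 140 °C exchanges in the allylic alkoxy group, and the resulting ketene N,O-acetal rearranges with the same suprafacial transfer to the γ,δ-unsaturated amide F3. Cp2Zr(H)Cl reduces F3 to the aldehyde F4, and NaBH4 in MeOH gives 16.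

**Step 9 (Mg-mediated ring closure).** The SN2 step at the β-branched primary tosylate may be slow against Wurtz dimerisation or attack at sulfur. The fallback closes ring B by acylation and then removes the oxygen. It sets out from acid 14 and returns at 19. Acid 14 is converted through mixed anhydride 15 with MeNHOMe·HCl into the Weinreb amide F5. Mg in THF forms the allylmagnesium chloride, which cyclises onto the amide to give the β,γ-unsaturated ketone F6. TsNHNH2 gives the tosylhydrazone F7, and catecholborane followed by NaOAc·3H2O reduces it to the methylene compound 19.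

**Step 10 (hydroazidation).** Discrimination between the two alkenes and the facial selectivity of radical trapping are not guaranteed. The fallback is an ionic azidomercuration–demercuration. It sets out from 19 and returns at 20. Hg(OAc)2 and NaN3 in THF/H2O react far faster with the 1,1-disubstituted alkene than with the trisubstituted one, and azide opens the mercurinium ion at the tertiary carbon from the convex face to give the β-azidoalkylmercury acetate F8. NaBH4/NaOH then removes mercury to give azide 20.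

## Further compounds

F1 | step 6 | 2-[(2R,5S)-5-chloro-2,6,6-trimethyloxan-2-yl]-N,N-dimethylacetamide | CN(C)C(=O)C[C@@]1(C)CC[C@H](Cl)C(C)(C)O1
F2 | step 6 | 2-[(2R,5S)-5-chloro-2,6,6-trimethyloxan-2-yl]-1,1-dimethoxy-N,N-dimethylethan-1-amine | CN(C)C(OC)(OC)C[C@@]1(C)CC[C@H](Cl)C(C)(C)O1
F3 | step 6 | (2R)-2-[(2R,5S)-5-chloro-2,6,6-trimethyloxan-2-yl]-2-[(1S,6R)-6-(3-chloroprop-1-en-2-yl)-3-methylcyclohex-2-en-1-yl]-N,N-dimethylacetamide | CC1=C[C@H]([C@@H](C(=O)N(C)C)[C@@]2(C)CC[C@H](Cl)C(C)(C)O2)[C@H](C(CCl)=C)CC1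
F4 | step 6 | (2R)-2-[(2R,5S)-5-chloro-2,6,6-trimethyloxan-2-yl]-2-[(1S,6R)-6-(3-chloroprop-1-en-2-yl)-3-methylcyclohex-2-en-1-yl]acetaldehyde | CC1=C[C@H]([C@@H](C=O)[C@@]2(C)CC[C@H](Cl)C(C)(C)O2)[C@H](C(CCl)=C)CC1
F5 | step 9 | (2R)-2-[(2R,5S)-5-chloro-2,6,6-trimethyloxan-2-yl]-2-[(1S,6R)-6-(3-chloroprop-1-en-2-yl)-3-methylcyclohex-2-en-1-yl]-N-methoxy-N-methylacetamide | CC1=C[C@H]([C@@H](C(=O)N(C)OC)[C@@]2(C)CC[C@H](Cl)C(C)(C)O2)[C@H](C(CCl)=C)CC1
F6 | step 9 | (4R,4aS,8aR)-4-[(2R,5S)-5-chloro-2,6,6-trimethyloxan-2-yl]-6-methyl-1-methylidene-1,4,4a,7,8,8a-hexahydronaphthalen-3(2H)-one | CC1=C[C@H]2[C@@H](CC1)C(=C)CC(=O)[C@H]2[C@@]1(C)CC[C@H](Cl)C(C)(C)O1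
F7 | step 9 | 4-methylbenzenesulfonylhydrazone of F6 | CC1=C[C@H]2[C@@H](CC1)C(=C)CC(=NNS(=O)(=O)c1ccc(C)cc1)[C@H]2[C@@]1(C)CC[C@H](Cl)C(C)(C)O1
F8 | step 10 | {[(1R,4R,4aS,8aR)-1-azido-4-[(2R,5S)-5-chloro-2,6,6-trimethyloxan-2-yl]-6-methyl-1,2,3,4,4a,7,8,8a-octahydronaphthalen-1-yl]methyl}mercury acetate | CC1=C[C@H]2[C@@H](CC1)[C@](C[Hg]OC(C)=O)(N=[N+]=[N-])CC[C@H]2[C@@]1(C)CC[C@H](Cl)C(C)(C)O1
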